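The numbers in the tables come from a simulation with constants of no real substance; scatter was added.

The catalyst charged stays in the flask in one form or another, so a flask's budget is its catalyst-minutes, charge times time, and that budget buys starting material consumed. Partner stands at 60.0 mM in Monday's, Thursday's and Sunday's as in the three runs, so it drops out of the comparison.

all flasks: starting material 20 mM

| run | partner | free catalyst | remark | time |
|---|---|---|---|---|
| blue | 60 mM | 0.88 mM | run made earlier |  |
| grey | 60 mM | 2.2 mM | run made earlier |  |
| violet | 60 mM | 3 mM | run made earlier |  |
| Monday's | 60.0 mM | 2.0 mM |  | 8.0 min |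
| Thursday's | 60.0 mM | 1.0 mM |  | 8.0 min |
| Sunday's | 60.0 mM | 4.0 mM |  | 8.0 min |

| run | time / min | catalyst intermediate A / % | target / % | starting material / % | catalyst intermediate B / % |
|---|---|---|---|---|---|
| blue | 1.33 | 1.0 | 2.0 | 95.1 | 1.4 |
| blue | 3.00 | 0.9 | 7.0 | 90.5 | 1.4 |
| blue | 4.00 | 1.0 | 8.8 | 87.8 | 1.5 |
| blue | 6.00 | 1.2 | 14.3 | 82.0 | 1.1 |
| grey | 1.33 | 2.7 | 4.6 | 86.8 | 4.8 |
| grey | 3.00 | 2.3 | 15.4 | 76.0 | 4.1 |
| grey | 4.00 | 3.0 | 22.1 | 69.8 | 3.2 |
| grey | 6.00 | 2.4 | 33.8 | 58.6 | 3.4 |
| violet | 0.667 | 5.0 | 0.9 | 86.6 | 5.5 |
| violet | 2.00 | 3.7 | 13.1 | 76.2 | 4.1 |
| violet | 4.00 | 3.3 | 29.5 | 60.2 | 4.2 |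
| violet | 6.00 | 3.2 | 44.0 | 46.2 | 3.5 |

(each reading ± 0.5 percentage points)

- the analysis behind the earlier runs scatters by 0.5 percentage points, standard deviation
- a reading or a percentage of target counts all its forms, free or not

* which of these there is most of at the end, counted by the starting material in it, Monday's (catalyst intermediate B / catalyst intermediate A / target / starting material)
* which of these there is most of at the end, counted by the starting material in it, Thursday's (catalyst intermediate B / catalyst intermediate A / target / starting material)
* which of these there is most of at the end, counted by the starting material in it, Sunday's (catalyst intermediate B / catalyst intermediate A / target / starting material)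
* final amount of the leader among these, as a percentage of the starting material charged, in Monday's
* final amount of the leader among these, as a percentage of the starting material charged, in Thursday's
* final amount of the leader among these, as a percentage of the starting material charged, in Sunday's

The price per mM consumed, read at the last reading, is 1.47 min in blue and 1.67 min in violet, so it climbs as [starting material] falls. Those readings span 5.28 mM·min to 18.0 mM·min. Thursday's budget of 8.00 mM·min and Monday's of 16.0 mM·min lie inside that span, so they hardly lean on any constant of mine. Sunday's 32.0 mM·min lies outside it, so the one number I must know well is how steeply the price climbs.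

I take the price as a fixed part plus a wait that grows as charge over [starting material], and I solve both from the last grey and violet readings, which gives a fixed part of 0.891 min and a wait at full charge of 0.545 min, both carrying the scatter of those readings. Summed over the fall, reaching 15.0 mM needs 7.59 mM·min, a little less than Thursday's budget. Reaching 10.0 mM needs 16.5 mM·min, a little more than Monday's. Reaching 4.00 mM needs 31.8 mM·min, which is about Sunday's budget.

So I expect starting material ahead on Thursday's and Monday's, near those levels. Sunday's mean turn time, the catalyst-minutes paid per mM consumed (the inverse of a mean turnover frequency), comes to 1.99 min. A wait off by 10 % moves Sunday's starting material by 2.4 percentage points. Violet's last reading holds 44.7 % of its catalyst as intermediates A and B, and taking that share off leaves Sunday's target near 71.1 %.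

The forecast has starting material ahead on Monday's at 52.5 %, starting material on Thursday's at 75 % and target on Sunday's at 69 %, “extrapolating with a falling rate” for the last.

Monday's gives starting material at 51.9 %. Thursday's gives starting material at 74.4 %. Sunday's gives target at 71.7 %.

    partner + catalyst intermediate A → catalyst intermediate B (k = 0.720 M⁻¹ s⁻¹)
    catalyst intermediate B → by-product + catalyst intermediate C (k = 0.0310 s⁻¹)
    catalyst intermediate D → free catalyst + target (k = 2.20 s⁻¹)
    starting material + free catalyst → catalyst intermediate A (k = 2.20 M⁻¹ s⁻¹)
    partner + target ⇌ idle adduct, settled at all times (K = 19.0 M⁻¹)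
    catalyst intermediate C ⇌ catalyst intermediate D (K = 1.90, k = 0.0590 s⁻¹)

Sunday's paid 1.98 min per mM consumed, beside my 1.99 min. Its catalyst charge is the main reason target leads: with that difference taken away, target is 22.0 %, not 71.7 %. The neighbour of Sunday's charged with 240 mM of partner leaves 12 % of its starting material, at a mean turn time of 1.81 min.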